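**Plan**

1. Retrosynthesis: the two MOM ethers are cut last. The C3 stereocentre is traced back through the cis C4 carbinol to the racemic isoflavanone, and this to its C3 allyl ester.
2. Ring C of that ester is cut at C2–C3 and at O1–C8a, giving formaldehyde and an alpha-aryl beta-keto allyl ester that carries fluorine on the later C8a. This ester is cut at C3–C4 into a ring B arylacetate and a ring A benzaldehyde.
3. Forward: the ring B chromene is made first (para-selective O-propargylation of 3,4-dihydroxybenzaldehyde, Claisen rearrangement/electrocyclisation) and homologated by one carbon to the allyl arylacetate. The ring A aldehyde comes from MOM protection and one methoxide SNAr. Aldol addition and oxidation join the halves.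
4. Ring C then closes in one operation: formaldehyde supplies C2 and O1, C3 attacks its carbon, and the new alkoxide displaces fluoride from C8a.
5. Enabling feature: the C4 carbonyl is ortho to C8a of ring A, while the C5 and C7 oxygens are meta to C8a. C8a therefore becomes an SNAr acceptor as soon as C3, which lies between the C4 carbonyl and the helper ester, is quaternary. The ester helper later leaves as CO2 and propene.
6. Stereochemistry: C3 (R) is set by catalyst-controlled transfer hydrogenation with dynamic kinetic resolution to the cis-(3R,4R) alcohol; reoxidation of C4 keeps it.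

Key step: step 11

Assumption (chemistry): RuCl[(R,R)-TsDPEN](p-cymene) is taken to give the (4R) carbinol, as it does with simple aryl alkyl ketones; if the opposite sense were found, the (S,S) complex would be used.

**Route**

Step 1
Reactants: 1 3,4-dihydroxybenzaldehyde; 2 3-chloro-3-methylbut-1-yne
Product: 3 3-hydroxy-4-[(2-methylbut-3-yn-2-yl)oxy]benzaldehyde
Conditions: K2CO3 (1.1 equiv), KI (cat.), DMF, 60 °C, argon
Reagents that add atoms: none
Why: Williamson-type O-propargylation in which the 4-OH, para to the formyl group and therefore the more acidic phenol, is deprotonated and alkylated selectively while the 3-OH stays free.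

Step 2
Reactants: 3 3-hydroxy-4-[(2-methylbut-3-yn-2-yl)oxy]benzaldehyde
Product: 5 8-hydroxy-2,2-dimethyl-2H-chromene-6-carbaldehyde, via 5-allenyl catechol aldehyde 4 (not isolated)
Conditions: PhNEt2, 180 °C
Reagents that add atoms: none
Why: Aryl propargyl ether Claisen rearrangement to the only free ortho position, followed by [1,5]-H shift and oxa-6π electrocyclisation, should give the 2,2-dimethylchromene with the untouched phenol at C8.

Step 3
Reactants: 5 8-hydroxy-2,2-dimethyl-2H-chromene-6-carbaldehyde
Product: 6 8-(methoxymethoxy)-2,2-dimethyl-2H-chromene-6-carbaldehyde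
Conditions: MOMCl, i-Pr2NEt, CH2Cl2, 0 °C to rt
Reagents that add atoms: chloromethyl methyl ether (MOMCl), COCCl
Why: Standard MOM ether formation; the acetal withstands the bases, fluoride, palladium and hydride used later.

Step 4
Reactants: 6 8-(methoxymethoxy)-2,2-dimethyl-2H-chromene-6-carbaldehyde
Product: 8 2-[8-(methoxymethoxy)-2,2-dimethyl-2H-chromen-6-yl]acetonitrile, via N-(1-tosylalkenyl)formamide 7 (not isolated)
Conditions: TosMIC, t-BuOK, DME, −40 °C; then MeOH, reflux
Reagents that add atoms: p-toluenesulfonylmethyl isocyanide (TosMIC), Cc1ccc(cc1)S(=O)(=O)C[N+]#[C-]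
Why: van Leusen reductive cyanation, in which the TosMIC anion adds to the aldehyde, the adduct opens to the N-formyl enamide and methanolysis with loss of sulfinate gives the one-carbon homologated nitrile.

Step 5
Reactants: 8 2-[8-(methoxymethoxy)-2,2-dimethyl-2H-chromen-6-yl]acetonitrile
Product: 9 2-[8-(methoxymethoxy)-2,2-dimethyl-2H-chromen-6-yl]acetic acid
Conditions: KOH, EtOH/H2O, reflux; then 1 M HCl to pH 4, 0 °C
Reagents that add atoms: water, O; potassium hydroxide, [K+].[OH-]
Why: Base hydrolysis of an arylacetonitrile, tolerated by the MOM ether and the chromene; cold acidification to pH 4 spares the acetal.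

Step 6
Reactants: 9 2-[8-(methoxymethoxy)-2,2-dimethyl-2H-chromen-6-yl]acetic acid
Product: 10 allyl 2-[8-(methoxymethoxy)-2,2-dimethyl-2H-chromen-6-yl]acetate
Conditions: allyl bromide, K2CO3, DMF, rt
Reagents that add atoms: allyl bromide, C=CCBr
Why: Carboxylate O-alkylation installs the allyl ester that later serves as the removable activating and blocking group at C3.

Step 7
Reactants: 11 2,6-difluoro-4-hydroxybenzaldehyde
Product: 12 2,6-difluoro-4-(methoxymethoxy)benzaldehyde
Conditions: MOMCl, i-Pr2NEt, CH2Cl2, 0 °C to rt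
Reagents that add atoms: chloromethyl methyl ether (MOMCl), COCCl
Why: MOM protection keeps the para oxygen from becoming a phenoxide, which would switch off both SNAr reactions on this ring.

Step 8
Reactants: 12 2,6-difluoro-4-(methoxymethoxy)benzaldehyde
Product: 13 2-fluoro-6-methoxy-4-(methoxymethoxy)benzaldehyde
Conditions: NaOMe (1.05 equiv), MeOH/THF, 0 °C to rt
Reagents that add atoms: sodium methoxide, C[O-].[Na+]
Why: SNAr of one of two equivalent ortho fluorines activated by the formyl group; one equivalent of methoxide should stop at mono-substitution because the new ortho methoxy group lowers the acceptor strength of the formyl group.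

Step 9
Reactants: 10 allyl 2-[8-(methoxymethoxy)-2,2-dimethyl-2H-chromen-6-yl]acetate; 13 2-fluoro-6-methoxy-4-(methoxymethoxy)benzaldehyde
Product: 14 allyl 3-[2-fluoro-6-methoxy-4-(methoxymethoxy)phenyl]-3-hydroxy-2-[8-(methoxymethoxy)-2,2-dimethyl-2H-chromen-6-yl]propanoate (racemic diastereomer mixture)
Conditions: LDA, THF, −78 °C; then 13; AcOH quench at −78 °C
Reagents that add atoms: none
Why: Aldol addition of the lithium ester enolate to a non-enolisable benzaldehyde, kept cold to avoid Ireland–Claisen rearrangement of the allyl ester enolate; the two new stereocentres need no control because both are destroyed in steps 10 and 11.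

Step 10
Reactants: 14 allyl 3-[2-fluoro-6-methoxy-4-(methoxymethoxy)phenyl]-3-hydroxy-2-[8-(methoxymethoxy)-2,2-dimethyl-2H-chromen-6-yl]propanoate
Product: 15 allyl 3-[2-fluoro-6-methoxy-4-(methoxymethoxy)phenyl]-2-[8-(methoxymethoxy)-2,2-dimethyl-2H-chromen-6-yl]-3-oxopropanoate (racemic)
Conditions: Dess–Martin periodinane (1.2 equiv), NaHCO3, CH2Cl2, 0 °C to rt
Reagents that add atoms: none
Why: Dess–Martin oxidation of the benzylic beta-hydroxy ester to the beta-keto ester under buffered conditions that spare the MOM ethers and the chromene.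

Step 11
Reactants: 15 allyl 3-[2-fluoro-6-methoxy-4-(methoxymethoxy)phenyl]-2-[8-(methoxymethoxy)-2,2-dimethyl-2H-chromen-6-yl]-3-oxopropanoate; 16 formaldehyde (used as paraformaldehyde)
Product: 18 allyl 5-methoxy-7-(methoxymethoxy)-3-[8-(methoxymethoxy)-2,2-dimethyl-2H-chromen-6-yl]-4-oxochromane-3-carboxylate (racemic), via hydroxymethyl aldol adduct 17 (not isolated)
Conditions: (CH2O)n (3 equiv), Cs2CO3 (1.5 equiv), DMF, rt to 60 °C
Reagents that add atoms: none
Why: Proposed new method: Cs2CO3 deprotonates C3 of 15 (flanked by the C4 carbonyl and the ester) and the enolate adds to formaldehyde (aldol hydroxymethylation, C2–C3 bond); this turns the delocalised enolate into a non-enolisable aryl ketone whose C4 carbonyl now activates the ortho C–F carbon (C8a), so the primary alkoxide of 17 adds at C8a to a Meisenheimer complex and expels fluoride (intramolecular SNAr, O1–C8a bond). The closest known reaction types are the carbonate-mediated hydroxymethylation of alpha-substituted beta-keto esters with formaldehyde, the alkoxide SNAr closure of 2-fluoroaryl ketones to chroman-4-ones, and tandem aldol–SNAr annulations of nitro-activated fluoroarenes; what is new is their union on a fluoroarene activated by the ketone alone. Ring C, the only ring closed, forms by ipso addition–elimination of the tethered alkoxide at C8a through a six-membered transition state. The quaternary C3 centre arises racemic because nothing in the substrate or reagents is chiral, and this is intended, since the centre is erased in step 12 and set in step 13. The step needs SNAr at C–F to win over retro-aldol, over C-to-O transfer of the aroyl group (deacylative methylenation), over attack at the ortho C–OMe carbon and over seven-membered closure of a hemiformal: retro-aldol only returns 15, the 2,6-disubstituted aroyl carbonyl is shielded against addition, fluoride is a far better nucleofuge than methoxide, and the C5 and C7 oxygens are meta to C8a and do not deactivate it. Fluoride loss is irreversible and should drain the aldol equilibrium towards 18.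

Step 12
Reactants: 18 allyl 5-methoxy-7-(methoxymethoxy)-3-[8-(methoxymethoxy)-2,2-dimethyl-2H-chromen-6-yl]-4-oxochromane-3-carboxylate
Product: 20 rac-5-methoxy-7-(methoxymethoxy)-3-[8-(methoxymethoxy)-2,2-dimethyl-2H-chromen-6-yl]chroman-4-one, via beta-keto acid 19 (not isolated)
Conditions: Pd(OAc)2 (5 mol %), PPh3 (20 mol %), HCO2H, Et3N, THF, rt
Reagents that add atoms: none
Why: Tsuji-type deallylation–decarboxylation, in which zerovalent palladium formed in situ ionises the allyl ester, formate reduces the allyl fragment to propene and the beta-keto acid loses CO2, removes the helper ester under mild conditions.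

Step 13
Reactants: 20 rac-5-methoxy-7-(methoxymethoxy)-3-[8-(methoxymethoxy)-2,2-dimethyl-2H-chromen-6-yl]chroman-4-one
Product: 21 (3R,4R)-5-methoxy-7-(methoxymethoxy)-3-[8-(methoxymethoxy)-2,2-dimethyl-2H-chromen-6-yl]chroman-4-ol (cis)
Conditions: RuCl[(R,R)-TsDPEN](p-cymene) (5 mol %), HCO2H/Et3N (5:2), EtOAc, 40 °C
Reagents that add atoms: none
Why: Noyori–Ikariya asymmetric transfer hydrogenation with dynamic kinetic resolution: C3 epimerises through the enol in the formate–amine medium, the (R,R) catalyst fixes C4 as (R), and hydride is delivered anti to the C3 aryl group of the faster-reacting ketone enantiomer, so the cis-(3R,4R) alcohol should form and C3 is set.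

Step 14
Reactants: 21 (3R,4R)-5-methoxy-7-(methoxymethoxy)-3-[8-(methoxymethoxy)-2,2-dimethyl-2H-chromen-6-yl]chroman-4-ol
Product: 22 (3R)-5-methoxy-7-(methoxymethoxy)-3-[8-(methoxymethoxy)-2,2-dimethyl-2H-chromen-6-yl]chroman-4-one
Conditions: Dess–Martin periodinane (1.2 equiv), NaHCO3, CH2Cl2, 0 °C
Reagents that add atoms: none
Why: Dess–Martin oxidation of the benzylic carbinol under buffered, base-free conditions returns the C4 ketone without an enolisation pathway, so the C3 configuration should be kept.

Step 15
Reactants: 22 (3R)-5-methoxy-7-(methoxymethoxy)-3-[8-(methoxymethoxy)-2,2-dimethyl-2H-chromen-6-yl]chroman-4-one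
Product: 23 (3R)-7-hydroxy-3-(8-hydroxy-2,2-dimethyl-2H-chromen-6-yl)-5-methoxychroman-4-one
Conditions: HCl (2 M) in MeOH/THF, rt to 40 °C
Reagents that add atoms: none
Why: Acid-catalysed acetal exchange removes both MOM ethers as dimethoxymethane; dilute acid at or below 40 °C is chosen because ketone enolisation at C3 and addition to the chromene double bond are expected to be slow there.

**Compound list**

1 | 3,4-dihydroxybenzaldehyde | O=Cc1ccc(O)c(O)c1 | starting material
2 | 3-chloro-3-methylbut-1-yne | C#CC(C)(C)Cl | starting material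
3 | 3-hydroxy-4-[(2-methylbut-3-yn-2-yl)oxy]benzaldehyde | O=Cc1ccc(OC(C)(C)C#C)c(O)c1 | intermediate
4 | 3,4-dihydroxy-5-(3-methylbuta-1,2-dien-1-yl)benzaldehyde | O=Cc1cc(C=C=C(C)C)c(O)c(O)c1 | intermediate (not isolated)
5 | 8-hydroxy-2,2-dimethyl-2H-chromene-6-carbaldehyde | O=Cc1cc(O)c2c(c1)C=CC(C)(C)O2 | intermediate
6 | 8-(methoxymethoxy)-2,2-dimethyl-2H-chromene-6-carbaldehyde | O=Cc1cc(OCOC)c2c(c1)C=CC(C)(C)O2 | intermediate
7 | N-{2-[8-(methoxymethoxy)-2,2-dimethyl-2H-chromen-6-yl]-1-tosylethenyl}formamide | O=CNC(=Cc1cc(OCOC)c2c(c1)C=CC(C)(C)O2)S(=O)(=O)c1ccc(C)cc1 | intermediate (not isolated)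
8 | 2-[8-(methoxymethoxy)-2,2-dimethyl-2H-chromen-6-yl]acetonitrile | N#CCc1cc(OCOC)c2c(c1)C=CC(C)(C)O2 | intermediate
9 | 2-[8-(methoxymethoxy)-2,2-dimethyl-2H-chromen-6-yl]acetic acid | OC(=O)Cc1cc(OCOC)c2c(c1)C=CC(C)(C)O2 | intermediate
10 | allyl 2-[8-(methoxymethoxy)-2,2-dimethyl-2H-chromen-6-yl]acetate | C=CCOC(=O)Cc1cc(OCOC)c2c(c1)C=CC(C)(C)O2 | intermediate
11 | 2,6-difluoro-4-hydroxybenzaldehyde | O=Cc1c(F)cc(O)cc1F | starting material
12 | 2,6-difluoro-4-(methoxymethoxy)benzaldehyde | O=Cc1c(F)cc(OCOC)cc1F | intermediate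
13 | 2-fluoro-6-methoxy-4-(methoxymethoxy)benzaldehyde | O=Cc1c(F)cc(OCOC)cc1OC | intermediate
14 | allyl 3-[2-fluoro-6-methoxy-4-(methoxymethoxy)phenyl]-3-hydroxy-2-[8-(methoxymethoxy)-2,2-dimethyl-2H-chromen-6-yl]propanoate (racemic, diastereomer mixture) | C=CCOC(=O)C(c1cc(OCOC)c2c(c1)C=CC(C)(C)O2)C(O)c1c(F)cc(OCOC)cc1OC | intermediate
15 | allyl 3-[2-fluoro-6-methoxy-4-(methoxymethoxy)phenyl]-2-[8-(methoxymethoxy)-2,2-dimethyl-2H-chromen-6-yl]-3-oxopropanoate (racemic) | C=CCOC(=O)C(c1cc(OCOC)c2c(c1)C=CC(C)(C)O2)C(=O)c1c(F)cc(OCOC)cc1OC | intermediate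
16 | formaldehyde (used as paraformaldehyde) | C=O | starting material
17 | allyl 3-[2-fluoro-6-methoxy-4-(methoxymethoxy)phenyl]-2-(hydroxymethyl)-2-[8-(methoxymethoxy)-2,2-dimethyl-2H-chromen-6-yl]-3-oxopropanoate (racemic, present as its alkoxide) | C=CCOC(=O)C(CO)(c1cc(OCOC)c2c(c1)C=CC(C)(C)O2)C(=O)c1c(F)cc(OCOC)cc1OC | intermediate (not isolated)
18 | allyl 5-methoxy-7-(methoxymethoxy)-3-[8-(methoxymethoxy)-2,2-dimethyl-2H-chromen-6-yl]-4-oxochromane-3-carboxylate (racemic) | C=CCOC(=O)C1(c2cc(OCOC)c3c(c2)C=CC(C)(C)O3)COc2cc(OCOC)cc(OC)c2C1=O | intermediate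
19 | 5-methoxy-7-(methoxymethoxy)-3-[8-(methoxymethoxy)-2,2-dimethyl-2H-chromen-6-yl]-4-oxochromane-3-carboxylic acid (racemic) | OC(=O)C1(c2cc(OCOC)c3c(c2)C=CC(C)(C)O3)COc2cc(OCOC)cc(OC)c2C1=O | intermediate (not isolated)
20 | rac-5-methoxy-7-(methoxymethoxy)-3-[8-(methoxymethoxy)-2,2-dimethyl-2H-chromen-6-yl]chroman-4-one | COc1cc(OCOC)cc2c1C(=O)C(c1cc(OCOC)c3c(c1)C=CC(C)(C)O3)CO2 | intermediate
21 | (3R,4R)-5-methoxy-7-(methoxymethoxy)-3-[8-(methoxymethoxy)-2,2-dimethyl-2H-chromen-6-yl]chroman-4-ol (cis) | COc1cc(OCOC)cc2c1[C@H](O)[C@H](c1cc(OCOC)c3c(c1)C=CC(C)(C)O3)CO2 | intermediate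
22 | (3R)-5-methoxy-7-(methoxymethoxy)-3-[8-(methoxymethoxy)-2,2-dimethyl-2H-chromen-6-yl]chroman-4-one | COc1cc(OCOC)cc2c1C(=O)[C@H](c1cc(OCOC)c3c(c1)C=CC(C)(C)O3)CO2 | intermediate
23 | (3R)-7-hydroxy-3-(8-hydroxy-2,2-dimethyl-2H-chromen-6-yl)-5-methoxychroman-4-one | COc1cc(O)cc2c1C(=O)[C@H](c1cc(O)c3c(c1)C=CC(C)(C)O3)CO2 | target

**Totals**

Total step count: 15. Longest linear sequence: 13 steps (steps 1 to 6, then 9 to 15).

**Steps most likely to fail**

Step 11 (bears the label). The ring-closing SNAr may be too slow on the electron-rich, twisted aroyl ring, so that reversible hydroxymethylation, aroyl transfer from carbon to oxygen with loss of the aroyl group, or base-induced loss of the allyl ester takes over. The fallback uses known chemistry and closes ring C at O1–C2 instead of O1–C8a. It sets out from 13. SNAr with sodium allyloxide (allyl alcohol, NaH, DMF, 0 °C to rt) replaces the fluorine and should give 2-(allyloxy)-6-methoxy-4-(methoxymethoxy)benzaldehyde F1. Aldol addition of the lithium enolate of 10, as in step 9, gives the beta-hydroxy ester allyl 3-[2-(allyloxy)-6-methoxy-4-(methoxymethoxy)phenyl]-3-hydroxy-2-[8-(methoxymethoxy)-2,2-dimethyl-2H-chromen-6-yl]propanoate F2. Dess–Martin oxidation gives the corresponding beta-keto ester F3. Pd(PPh3)4 with morpholine in THF then removes the aryl allyl ether and the allyl ester together, with loss of CO2, to give the 2-hydroxydeoxybenzoin 1-[2-hydroxy-6-methoxy-4-(methoxymethoxy)phenyl]-2-[8-(methoxymethoxy)-2,2-dimethyl-2H-chromen-6-yl]ethan-1-one F4. Heating F4 with paraformaldehyde and Et2NH in MeOH (alpha-methylenation, then oxa-Michael addition of the phenol) should give the racemic isoflavanone, and the route is rejoined at 20.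

Step 13. Hydride transfer to the hindered, electron-rich C4 carbonyl next to the C5 methoxy group may be slow, and racemisation at C3 may not keep pace, which would erode both diastereo- and enantioselectivity. The fallback sets out from 18 and returns at 22, bypassing 20 and 21: a decarboxylative asymmetric protonation with Pd2(dba)3, (CF3)3-t-BuPHOX and Meldrum's acid in THF at 40 °C. The allyl ester is ionised, CO2 is lost, and the chiral palladium enolate is protonated enantioselectively. The ligand antipode that delivers the (R) ketone would be fixed in a test run. Its selectivity is expected to depend on the steric demand of the 3-aryl group, which is why it is the fallback and not the main route. No new isolated compound arises.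

Step 15. Acid-promoted enolisation at C3 (loss of enantiopurity) and acid addition to the chromene double bond may accompany acetal cleavage. The fallback switches protecting groups at the last configurationally inert stage. It sets out from 18, which has no epimerisable centre. HCl in MeOH removes both MOM ethers and should give allyl 7-hydroxy-3-(8-hydroxy-2,2-dimethyl-2H-chromen-6-yl)-5-methoxy-4-oxochromane-3-carboxylate F5. TBSCl and imidazole in DMF give the bis-silyl ether allyl 7-[(tert-butyldimethylsilyl)oxy]-3-{8-[(tert-butyldimethylsilyl)oxy]-2,2-dimethyl-2H-chromen-6-yl}-5-methoxy-4-oxochromane-3-carboxylate F6. The conditions of steps 12, 13 and 14 then give in turn the racemic bis-silyl isoflavanone F7, the cis-(3R,4R) bis-silyl chroman-4-ol F8 and the (3R) bis-silyl chroman-4-one F9. HF·pyridine buffered with pyridine in THF at 0 °C cleaves the aryl silyl ethers without acid or base strong enough to enolise the ketone, and the route is rejoined at 23.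

**Further compounds**

F1 | step 11 | 2-(allyloxy)-6-methoxy-4-(methoxymethoxy)benzaldehyde | O=Cc1c(OCC=C)cc(OCOC)cc1OC
F2 | step 11 | allyl 3-[2-(allyloxy)-6-methoxy-4-(methoxymethoxy)phenyl]-3-hydroxy-2-[8-(methoxymethoxy)-2,2-dimethyl-2H-chromen-6-yl]propanoate | C=CCOC(=O)C(c1cc(OCOC)c2c(c1)C=CC(C)(C)O2)C(O)c1c(OCC=C)cc(OCOC)cc1OC
F3 | step 11 | allyl 3-[2-(allyloxy)-6-methoxy-4-(methoxymethoxy)phenyl]-2-[8-(methoxymethoxy)-2,2-dimethyl-2H-chromen-6-yl]-3-oxopropanoate | C=CCOC(=O)C(c1cc(OCOC)c2c(c1)C=CC(C)(C)O2)C(=O)c1c(OCC=C)cc(OCOC)cc1OC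
F4 | step 11 | 1-[2-hydroxy-6-methoxy-4-(methoxymethoxy)phenyl]-2-[8-(methoxymethoxy)-2,2-dimethyl-2H-chromen-6-yl]ethan-1-one | COCOc1cc(O)c(C(=O)Cc2cc(OCOC)c3c(c2)C=CC(C)(C)O3)c(OC)c1
F0 | step 13 | none | none
F5 | step 15 | allyl 7-hydroxy-3-(8-hydroxy-2,2-dimethyl-2H-chromen-6-yl)-5-methoxy-4-oxochromane-3-carboxylate (racemic) | C=CCOC(=O)C1(c2cc(O)c3c(c2)C=CC(C)(C)O3)COc2cc(O)cc(OC)c2C1=O
F6 | step 15 | allyl 7-[(tert-butyldimethylsilyl)oxy]-3-{8-[(tert-butyldimethylsilyl)oxy]-2,2-dimethyl-2H-chromen-6-yl}-5-methoxy-4-oxochromane-3-carboxylate (racemic) | C=CCOC(=O)C1(c2cc(O[Si](C)(C)C(C)(C)C)c3c(c2)C=CC(C)(C)O3)COc2cc(O[Si](C)(C)C(C)(C)C)cc(OC)c2C1=O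
F7 | step 15 | rac-7-[(tert-butyldimethylsilyl)oxy]-3-{8-[(tert-butyldimethylsilyl)oxy]-2,2-dimethyl-2H-chromen-6-yl}-5-methoxychroman-4-one | COc1cc(O[Si](C)(C)C(C)(C)C)cc2c1C(=O)C(c1cc(O[Si](C)(C)C(C)(C)C)c3c(c1)C=CC(C)(C)O3)CO2
F8 | step 15 | (3R,4R)-7-[(tert-butyldimethylsilyl)oxy]-3-{8-[(tert-butyldimethylsilyl)oxy]-2,2-dimethyl-2H-chromen-6-yl}-5-methoxychroman-4-ol | COc1cc(O[Si](C)(C)C(C)(C)C)cc2c1[C@H](O)[C@H](c1cc(O[Si](C)(C)C(C)(C)C)c3c(c1)C=CC(C)(C)O3)CO2
F9 | step 15 | (3R)-7-[(tert-butyldimethylsilyl)oxy]-3-{8-[(tert-butyldimethylsilyl)oxy]-2,2-dimethyl-2H-chromen-6-yl}-5-methoxychroman-4-one | COc1cc(O[Si](C)(C)C(C)(C)C)cc2c1C(=O)[C@H](c1cc(O[Si](C)(C)C(C)(C)C)c3c(c1)C=CC(C)(C)O3)CO2
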